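The constants used here are made up; no experiment stands behind them.

The stirred vessel holds two solids, each dissolving at its own pace, and what has dissolved couples to product.

solid substrate 5.0 × 10⁻⁴ M; solid reagent 0.500 mM; time 40 s

    solid substrate ⇌ dissolved substrate, rate k1*(cs1 - [dissolved substrate]) while solid is left; crystals form when [dissolved substrate] > cs1 (cs1 = 0.22 mM, k1 = 0.085 s⁻¹)
    solid reagent ⇌ coupling partner, rate k2*(cs2 - [coupling partner]) while solid is left; crystals form when [coupling partner] > cs2 (cs2 = 0.25 mM, k2 = 0.24 s⁻¹)
    dissolved substrate + coupling partner → product (k3 = 2600 L mol⁻¹ s⁻¹)

1. amount of product at 40 s, in percent of the solid substrate charged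
2. concentration of dissolved substrate in solution at 40 s, in percent of saturation

Both dissolved species start at zero, so product starts with zero slope, while [dissolved substrate] climbs at 0.0187 mM s⁻¹ and [coupling partner] at 0.0600 mM s⁻¹. If [coupling partner] lies near 0.25 mM, dissolved substrate is consumed pseudo-first-order at 0.650 s⁻¹, faster than its dissolving coefficient of 0.085 s⁻¹. My reckoning therefore keeps [dissolved substrate] low and draws product as a nearly straight line, ending at a knee given by the emptying time, the charged solid divided by its full dissolving pace:

emptying time = 26.7 s

Solid reagent at its own full pace needs 8.33 s, which is shorter, so the dissolving of solid substrate is taken as the rate-limiting step. The charges are equal, so past the knee [dissolved substrate] equals [coupling partner], and the curve runs toward the whole charge along a second-order tail. Setting its starting value aside: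

[dissolved substrate] at 40 s ≈ inverse of 2600 L mol⁻¹ s⁻¹ × (40 s − 26.7 s) = 0.0290 mM

y ≈ 94.2 %, sat ≈ 13.2 %

The forecast gives y = 94.3 % (92.5 % to 95.5 %) and sat = 13 % (10.5 % to 16 %), holding that “the dissolved concentrations then stay equal and decay by second-order kinetics”.

The flask gives y = 94.6 % and sat = 12.2 %, inside both forecast ranges. At 15.8 s the half-life of dissolved substrate against coupling is 1.5 s, shorter than the run, and the emptying time also lies below the run, with 0 % solid substrate at 40.0 s. The forecast for y fails in this flask if solid substrate goes to 5.40 × 10⁻⁴ M, which shifts y by 5 points, or if, with the charges held, the rate constant of step 3 is doubled, which gives 97.4 %, above the forecast's high end. A second flask, the same but charged with 0.0013 M of solid substrate, has an emptying time of 69.5 s, longer than the run, so at least 42.4 % of its solid must remain, and it holds 54.4 %.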